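**The clock.** Take J, the substrate, and count how many e-foldings of it have gone into X: N = ln(c/(c − x)), with c the J charged and x the X read. A steady N per minute marks a pseudo-first-order clock.

| flask | J | E | time |
|---|---|---|---|
| alpha | 0.400 M | 0.800 M |  |
| zeta | 0.400 M | 1.20 M |  |
| theta | 0.800 M | 0.800 M |  |
| epsilon | 0.400 M | 2.40 M | 38 min |

| alpha run: time / min | alpha run: [X] / M | zeta run: time / min | zeta run: [X] / M | theta run: time / min | theta run: [X] / M |
|---|---|---|---|---|---|
| 1.5 | 0.0208 | 1.5 | 0.0148 | 1.5 | 0.0481 |
| 2.6 | 0.0398 | 2.6 | 0.0294 | 2.6 | 0.1132 |
| 4.4 | 0.0735 | 4.4 | 0.0462 | 4.4 | 0.2175 |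
| 7.6 | 0.1262 | 7.6 | 0.0804 | 7.6 | 0.3638 |
| 13 | 0.2000 | 13 | 0.1326 | 13 | 0.5367 |
| 22 | 0.2727 | 22 | 0.1959 | 22 | 0.6666 |
| 38 | 0.3439 | 38 | 0.2763 | 38 | 0.7237 |

(readings scatter by 0.002 M)

* reaction order in [J] at the outset, round the charge of the alpha run, defined at two percent of the J turned into X (one fixed amount of X, the same in the runs compared)
* reaction order in [E] at the outset, round the charge of the alpha run, defined at two percent of the J turned into X
* X in the epsilon run at 38 min, as a share of the J charged

- Overall: J + E -> X.
- Constant volume, constant temperature.
- Bound and free are read together.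
- "The second partner" is E.
- An order is taken over about fifteen percent of the charge, up and down.

**The exponent.** At 38 min the alpha flask stands at N = 1.96 and the zeta flask at the lower N = 1.17. Go to logarithms and divide the fall in ln N by the rise in ln [E]. This gives m = 1.27, the braking exponent: the share by which the clock slows for each share of added E, late in the runs.

**My reckoning.** Epsilon holds 2.40 M of E against the 1.20 M of zeta, so scale N by that ratio raised to −m. This gives N = 0.487, and a share of 38.5% of the J turned into X.

**The test.** Check whether one number per flask is enough. Alpha runs at 0.0520 /min at 22 min and 0.0516 /min at 38 min, so it serves there. Theta, with J equal to E, drops from 0.0814 /min to 0.0618 /min, so it fails there. Epsilon holds 6.00 of E per J, more than the 2.00 of alpha, so keep the clock.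

**The forecast.** It gives 33% (22% to 43%), less than my share, with orders of 1.2 (0.7 to 1.9) in J and −0.8 (−1.4 to −0.3) in E at the outset. Its ground for the later course: “E inhibits, with an apparent order of about −1.3 later in the runs”.

**The result.** The epsilon flask gives 39.4%, with orders of 0.97 in J and −0.55 in E at the outset.

    J ⇌ Q (0.8280 /min, 0.04476 /min)
    Q + E → X (3.174 /M/min)
    2 J → Rx (0.6600 /M/min)
    J + E ⇌ JE, settled at all times (30.40 /M)

**The exponent reused.** That share means N = 0.501, so from zeta to epsilon the exponent is 1.22, beside m = 1.27. The outset order in E is shallower than this late braking. Now take the alpha flask's time to X at 50.0% of the J charged, 13.2 min, scale it from N = 0.693 down to N = 0.288, which belongs to X at 25.0% of the J charged, and stretch it by the E ratio raised to m. This puts the zeta flask at that 25.0% at 9.20 min, and that flask reads 9.57 min.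

The numbers in the tables come from a simulation on assumed constants, noise included.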